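**Retrosynthetic overview**

1. The target is read as an unsymmetrical cyclobutane diester with the two aryl groups cis. The carboxyl cis to both aryls carries the (6R)-amino alcohol (O cis to the piperidine ring); the carboxyl trans to them carries its (6S)-epimer. Both esters come from one amino alcohol: O-acylation (retention) and Mitsunobu esterification (inversion). The alcohol unit is numbered as cyclopenta[c]pyridine: C1, N2, C3, C4(Me), C4a, C5, C6(O), C7(Me), C7a.
2. The cyclobutane ring is bought as a trans-1,3-dicarboxylic acid monoester. Both aryl–ring bonds are made by an amide-directed double C–H arylation, which fixes all four ring stereocentres; the amide carbon later becomes the ester cis to the aryls.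
3. The amino alcohol comes (ketone reduction, enone hydrogenation with C7 equilibration, carbamate to N-methyl) from a bicyclic enone, made by an intramolecular Pauson–Khand reaction of an acyclic 1,7-enyne carbamate with one stereocentre (C4, from a copper-catalysed asymmetric allylic methylation).
4. Enabling feature: ring C4a–C5–C6–C7–C7a is a cyclopentanol whose carbinol carbon C6 lies between unsubstituted C5H2 and methyl-bearing C7, and it shares bond C4a–C7a with the piperidine ring closed through N2. So C6 = CO, C4a–C5 = a vinyl group, C7–C7a = a methyl-capped alkyne, N2 = the tether.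
5. Ring order: piperidine and cyclopentenone rings are formed together in the key step (bonds C4a–C7a, C5–C6, C6–C7); the cyclobutane ring is purchased; no other ring is formed.

Key step: step 4

Assumption: the sense of induction of Taniaphos in the allylic methylation is not relied on from memory; the ligand enantiomer that delivers the (R)-configured carbamate is the one meant (both are sold).
Assumption: trans-3-(methoxycarbonyl)cyclobutane-1-carboxylic acid is bought as the pure trans isomer (catalogue building block).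

**Route**

Step 1
Reactants: 1 but-2-yn-1-amine hydrochloride
Product: 2 methyl but-2-yn-1-ylcarbamate
Conditions: ClCO2Me (1.1 equiv), NaOH (2.2 equiv), CH2Cl2/H2O, 0 °C → rt
Reagents that add atoms: methyl chloroformate, COC(=O)Cl
Why: Schotten–Baumann acylation of the amine liberated in situ gives the carbamate that serves as the non-basic nitrogen tether of the key step and as the latent N-methyl group.

Step 2
Reactants: 2 methyl but-2-yn-1-ylcarbamate; 3 (E)-1,4-dibromobut-2-ene (3 equiv)
Product: 4 methyl (E)-(4-bromobut-2-en-1-yl)(but-2-yn-1-yl)carbamate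
Conditions: NaH (1.1 equiv), DMF, 0 °C, anion added slowly to 3
Reagents that add atoms: none
Why: N-alkylation of the sodium carbamate by SN2 at the primary allylic bromide, with the anion added slowly to excess 3 so that the second bromide survives; the E geometry is not touched.

Step 3
Reactants: 4 methyl (E)-(4-bromobut-2-en-1-yl)(but-2-yn-1-yl)carbamate
Product: 5 methyl (R)-(but-2-yn-1-yl)(2-methylbut-3-en-1-yl)carbamate
Conditions: MeMgBr (1.2 equiv), CuBr·SMe2 (5 mol%), Taniaphos (6 mol%, enantiomer giving R), CH2Cl2, −78 °C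
Reagents that add atoms: methylmagnesium bromide, C[Mg]Br
Why: Copper-catalysed enantioselective allylic alkylation (SN2′): anti oxidative addition of ligand-bound monovalent copper gives a γ-σ-allyl trivalent copper species that reductively eliminates the methyl group at the inner carbon, so the ligand sets the stereocentre (later C4) and the branched product should dominate, as known for (E)-4-bromobut-2-enyl substrates carrying protected heteroatoms.

Step 4
Reactants: 5 methyl (R)-(but-2-yn-1-yl)(2-methylbut-3-en-1-yl)carbamate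
Product: 7 methyl (4R,4aR)-4,7-dimethyl-6-oxo-1,3,4,4a,5,6-hexahydro-2H-cyclopenta[c]pyridine-2-carboxylate, via alkyne–hexacarbonyldicobalt complex 6 (not isolated)
Conditions: Co2(CO)8 (1.1 equiv), CH2Cl2, rt; then Me3NO·2H2O (8 equiv), 0 °C → rt
Reagents that add atoms: dicobalt octacarbonyl (one CO becomes C6=O), O=C=[Co](=C=O)(=C=O)(=C=O)[Co](=C=O)(=C=O)(=C=O)=C=O
Why: Pauson–Khand [2+2+1] cycloaddition: complex 6 loses one CO on N-oxide oxidation, the vinyl group coordinates and inserts into the Co–C7a bond (bond C4a–C7a, closing the piperidine ring), CO then inserts into the new Co–C5 bond (bond C5–C6) and reductive elimination joins C6 to C7, closing the cyclopentenone. The closest known reaction type is the N-oxide-promoted intramolecular Pauson–Khand reaction of nitrogen-tethered 1,7-enynes bearing a carbamate or sulfonamide, which gives cyclopenta[c]pyridin-6-ones. The piperidine ring closes by a 6-exo-type migratory insertion of the alkene into the cobalt–alkenyl bond, and the cyclopentenone ring by carbonyl insertion and reductive elimination at cobalt, both in the same operation. The one new stereocentre, C4a, is controlled by the C4 methyl group, which sits pseudo-equatorial in the chair-like insertion transition state and so should end trans to the C4a–C5 bond (cis to H4a). The step needs only this 1,2-diastereoselectivity: the tether fixes the regiochemistry, the methyl cap on the alkyne suppresses alkyne–alkyne side reactions and places the methyl group on C7, and the carbamate keeps a basic nitrogen away from cobalt.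

Step 5
Reactants: 7 methyl (4R,4aR)-4,7-dimethyl-6-oxo-1,3,4,4a,5,6-hexahydro-2H-cyclopenta[c]pyridine-2-carboxylate
Product: 9 methyl (4R,4aR,7R,7aS)-4,7-dimethyl-6-oxooctahydro-2H-cyclopenta[c]pyridine-2-carboxylate, via 7-epi-ketone 8 (not isolated)
Conditions: H2 (4 atm), 10% Pd/C, MeOH, rt; filter; NaOMe (0.3 equiv), MeOH, rt
Reagents that add atoms: none
Why: Heterogeneous hydrogenation should deliver H2 to the tetrasubstituted enone from the face of H4a (the other face is covered by C3 and C4 of the piperidine ring), which sets C7a with the cis ring fusion but leaves the C7 methyl on the concave face in 8; catalytic methoxide then equilibrates the only enolisable stereocentre, C7, to the more stable epimer with methyl trans to the C7a–C1 bond.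

Step 6
Reactants: 9 methyl (4R,4aR,7R,7aS)-4,7-dimethyl-6-oxooctahydro-2H-cyclopenta[c]pyridine-2-carboxylate
Product: 10 methyl (4R,4aR,6R,7R,7aS)-6-hydroxy-4,7-dimethyloctahydro-2H-cyclopenta[c]pyridine-2-carboxylate
Conditions: NaBH4, MeOH, −20 °C
Reagents that add atoms: none
Why: Borohydride reduction in which hydride should add to C6 from the convex face (the side of H4a and H7a), away from the piperidine ring that covers the concave face, a small hydride tolerating the adjacent methyl group as in the trans-selective reduction of 2-methylcyclopentanone, so that the hydroxyl ends cis to the piperidine ring and trans to the C7 methyl (6R).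

Step 7
Reactants: 10 methyl (4R,4aR,6R,7R,7aS)-6-hydroxy-4,7-dimethyloctahydro-2H-cyclopenta[c]pyridine-2-carboxylate
Product: 11 (4R,4aR,6R,7R,7aS)-2,4,7-trimethyloctahydro-1H-cyclopenta[c]pyridin-6-ol
Conditions: LiAlH4 (4 equiv), THF, 0 °C → reflux; aqueous NaOH work-up
Reagents that add atoms: none
Why: Hydride reduction of the methyl carbamate to the N-methyl amine (via the hemiaminal and the iminium ion), which turns the tether-protecting group into the N-methyl group of the target without touching a stereocentre.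

Step 8
Reactants: 12 4-iodo-2-methoxyphenol
Product: 13 1-(benzyloxy)-4-iodo-2-methoxybenzene
Conditions: BnBr, K2CO3, acetone, reflux
Reagents that add atoms: benzyl bromide, BrCc1ccccc1
Why: Williamson ether synthesis on the phenoxide; the benzyl ether withstands every later step and leaves by hydrogenolysis at the end.

Step 9
Reactants: 14 trans-3-(methoxycarbonyl)cyclobutane-1-carboxylic acid; 15 2-(methylsulfanyl)aniline
Product: 16 methyl trans-3-{[2-(methylsulfanyl)phenyl]carbamoyl}cyclobutane-1-carboxylate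
Conditions: EDC·HCl (1.3 equiv), DMAP (0.2 equiv), CH2Cl2, rt
Reagents that add atoms: none
Why: Carbodiimide amide coupling installs the bidentate N,S directing group on the free carboxyl; the trans relationship of the two ring substituents is not affected.

Step 10
Reactants: 16 methyl trans-3-{[2-(methylsulfanyl)phenyl]carbamoyl}cyclobutane-1-carboxylate; 13 1-(benzyloxy)-4-iodo-2-methoxybenzene (3 equiv)
Product: 17 methyl r-1,t-2,t-3,t-4-2,4-bis[4-(benzyloxy)-3-methoxyphenyl]-3-{[2-(methylsulfanyl)phenyl]carbamoyl}cyclobutane-1-carboxylate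
Conditions: Pd(OAc)2 (15 mol%), Ag2CO3 (2 equiv), PivOH (1 equiv), t-BuOH, 85 °C
Reagents that add atoms: none
Why: Twofold palladium-catalysed amide-directed β-C(sp3)–H arylation: N,S-chelated divalent palladium cleaves in turn the two methylene C–H bonds cis to the amide (pivalate-assisted concerted metalation–deprotonation), oxidative addition of 13 gives tetravalent palladium and reductive elimination forms each aryl–carbon bond with retention, so both aryl groups should end cis to the amide and trans to the ester, as known for cyclobutanecarboxamides and 1,3-cyclobutanedicarboxylic acid derivatives.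

Step 11
Reactants: 17 methyl r-1,t-2,t-3,t-4-2,4-bis[4-(benzyloxy)-3-methoxyphenyl]-3-{[2-(methylsulfanyl)phenyl]carbamoyl}cyclobutane-1-carboxylate
Product: 19 r-1,c-2,t-3,c-4-2,4-bis[4-(benzyloxy)-3-methoxyphenyl]-3-(methoxycarbonyl)cyclobutane-1-carboxylic acid, via N-Boc anilide 18 (not isolated)
Conditions: Boc2O (3 equiv), DMAP (0.3 equiv), MeCN, rt; then LiOH·H2O (2 equiv), 30% H2O2 (5 equiv), THF/H2O, 0 °C; Na2SO3; dilute HCl to pH 3
Reagents that add atoms: di-tert-butyl dicarbonate, CC(C)(C)OC(=O)OC(=O)OC(C)(C)C (its atoms stay in 18 only); hydrogen peroxide, OO (as LiOOH it delivers the oxygen of the new acid OH)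
Why: N-acylation twists the anilide out of conjugation and the small α-effect nucleophile LiOOH should then attack the imide carbonyl at 0 °C much faster than the flanked methyl ester (acyl substitution as in the cleavage of N-acyl oxazolidinones), under conditions too weakly basic to enolise the ring carbon whose carboxyl stays cis to both aryl groups.

Step 12
Reactants: 19 r-1,c-2,t-3,c-4-2,4-bis[4-(benzyloxy)-3-methoxyphenyl]-3-(methoxycarbonyl)cyclobutane-1-carboxylic acid; 11 (4R,4aR,6R,7R,7aS)-2,4,7-trimethyloctahydro-1H-cyclopenta[c]pyridin-6-ol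
Product: 21 1-methyl 3-[(4R,4aR,6R,7R,7aS)-2,4,7-trimethyloctahydro-1H-cyclopenta[c]pyridin-6-yl] r-1,t-2,t-3,t-4-2,4-bis[4-(benzyloxy)-3-methoxyphenyl]cyclobutane-1,3-dicarboxylate, via acid chloride 20 (not isolated)
Conditions: 1-chloro-N,N,2-trimethylprop-1-en-1-amine (1.2 equiv), CH2Cl2, 0 °C → rt; then 11 (1.2 equiv), DMAP (2 equiv), CH2Cl2, 0 °C → rt; aqueous NaHCO3 work-up
Reagents that add atoms: 1-chloro-N,N,2-trimethylprop-1-en-1-amine, CC(C)=C(Cl)N(C)C (its chlorine stays in 20 only)
Why: Acid chloride formation under neutral conditions with the α-chloroenamine followed by DMAP-catalysed O-acylation, which leaves C6 of the alcohol untouched (retention, 6R) and puts this unit on the carboxyl cis to both aryl groups; should a ketene arise by loss of HCl, protonation of the enol from the face opposite to the two aryl groups would restore the same ring configuration.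

Step 13
Reactants: 21 1-methyl 3-[(4R,4aR,6R,7R,7aS)-2,4,7-trimethyloctahydro-1H-cyclopenta[c]pyridin-6-yl] r-1,t-2,t-3,t-4-2,4-bis[4-(benzyloxy)-3-methoxyphenyl]cyclobutane-1,3-dicarboxylate
Product: 22 r-1,t-2,t-3,t-4-2,4-bis[4-(benzyloxy)-3-methoxyphenyl]-3-({[(4R,4aR,6R,7R,7aS)-2,4,7-trimethyloctahydro-1H-cyclopenta[c]pyridin-6-yl]oxy}carbonyl)cyclobutane-1-carboxylic acid
Conditions: Me3SnOH (5 equiv), 1,2-dichloroethane, 80 °C; pH 7 buffer work-up
Reagents that add atoms: trimethyltin hydroxide, C[Sn](C)(C)O (delivers the oxygen of the new acid OH)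
Why: Trimethyltin hydroxide cleaves the methyl ester by tin carboxylate formation under near-neutral conditions, selectively over the hindered secondary ester and without enolising the ring carbon next to it.

Step 14
Reactants: 22 r-1,t-2,t-3,t-4-2,4-bis[4-(benzyloxy)-3-methoxyphenyl]-3-({[(4R,4aR,6R,7R,7aS)-2,4,7-trimethyloctahydro-1H-cyclopenta[c]pyridin-6-yl]oxy}carbonyl)cyclobutane-1-carboxylic acid; 11 (4R,4aR,6R,7R,7aS)-2,4,7-trimethyloctahydro-1H-cyclopenta[c]pyridin-6-ol
Product: 23 1-[(4R,4aR,6S,7R,7aS)-2,4,7-trimethyloctahydro-1H-cyclopenta[c]pyridin-6-yl] 3-[(4R,4aR,6R,7R,7aS)-2,4,7-trimethyloctahydro-1H-cyclopenta[c]pyridin-6-yl] r-1,t-2,t-3,t-4-2,4-bis[4-(benzyloxy)-3-methoxyphenyl]cyclobutane-1,3-dicarboxylate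
Conditions: PPh3 (2.5 equiv), DIAD (2.5 equiv), THF, 0 °C → rt
Reagents that add atoms: none
Why: Mitsunobu esterification: the carboxylate of 22 displaces the oxyphosphonium group of 11 in an SN2 reaction from the convex face with inversion at C6 (6R to 6S), which creates the epimeric alcohol unit on the carboxyl trans to the aryl groups without any activation of an acyl group.

Step 15
Reactants: 23 1-[(4R,4aR,6S,7R,7aS)-2,4,7-trimethyloctahydro-1H-cyclopenta[c]pyridin-6-yl] 3-[(4R,4aR,6R,7R,7aS)-2,4,7-trimethyloctahydro-1H-cyclopenta[c]pyridin-6-yl] r-1,t-2,t-3,t-4-2,4-bis[4-(benzyloxy)-3-methoxyphenyl]cyclobutane-1,3-dicarboxylate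
Product: 24 CNP0283097.4 (the same diester with two 4-hydroxy-3-methoxyphenyl groups)
Conditions: H2 (1 atm), 10% Pd/C, EtOAc/MeOH, rt
Reagents that add atoms: none
Why: Hydrogenolysis of the two aryl benzyl ethers on palladium under neutral conditions, which leaves the esters, the tertiary amines and the cyclobutane untouched.

**Compound list**

1 | but-2-yn-1-amine hydrochloride | CC#CCN.Cl | starting material
2 | methyl but-2-yn-1-ylcarbamate | CC#CCNC(=O)OC | intermediate
3 | (E)-1,4-dibromobut-2-ene | BrC/C=C/CBr | starting material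
4 | methyl (E)-(4-bromobut-2-en-1-yl)(but-2-yn-1-yl)carbamate | CC#CCN(C/C=C/CBr)C(=O)OC | intermediate
5 | methyl (R)-(but-2-yn-1-yl)(2-methylbut-3-en-1-yl)carbamate | CC#CCN(C[C@@H](C=C)C)C(=O)OC | intermediate
6 | hexacarbonyldicobalt complex of the alkyne of 5 | COC(=O)N(C[C@@H](C=C)C)CC12C3(C)[Co]1(=C=O)(=C=O)(=C=O)[Co]23(=C=O)(=C=O)=C=O | intermediate
7 | methyl (4R,4aR)-4,7-dimethyl-6-oxo-1,3,4,4a,5,6-hexahydro-2H-cyclopenta[c]pyridine-2-carboxylate | O=C1C[C@H]2C(CN(C(=O)OC)C[C@@H]2C)=C1C | intermediate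
8 | methyl (4R,4aR,7S,7aS)-4,7-dimethyl-6-oxooctahydro-2H-cyclopenta[c]pyridine-2-carboxylate (7-epi-ketone) | O=C1C[C@H]2[C@H](CN(C(=O)OC)C[C@@H]2C)[C@@H]1C | intermediate
9 | methyl (4R,4aR,7R,7aS)-4,7-dimethyl-6-oxooctahydro-2H-cyclopenta[c]pyridine-2-carboxylate | O=C1C[C@H]2[C@H](CN(C(=O)OC)C[C@@H]2C)[C@H]1C | intermediate
10 | methyl (4R,4aR,6R,7R,7aS)-6-hydroxy-4,7-dimethyloctahydro-2H-cyclopenta[c]pyridine-2-carboxylate | O[C@@H]1C[C@H]2[C@H](CN(C(=O)OC)C[C@@H]2C)[C@H]1C | intermediate
11 | (4R,4aR,6R,7R,7aS)-2,4,7-trimethyloctahydro-1H-cyclopenta[c]pyridin-6-ol (OH cis to the piperidine ring, trans to the C7 methyl) | O[C@@H]1C[C@H]2[C@H](CN(C)C[C@@H]2C)[C@H]1C | intermediate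
12 | 4-iodo-2-methoxyphenol | COc1cc(I)ccc1O | starting material
13 | 1-(benzyloxy)-4-iodo-2-methoxybenzene | COc1cc(I)ccc1OCc1ccccc1 | intermediate
14 | trans-3-(methoxycarbonyl)cyclobutane-1-carboxylic acid | O=C(O)[C@H]1C[C@H](C(=O)OC)C1 | starting material
15 | 2-(methylsulfanyl)aniline | CSc1ccccc1N | starting material
16 | methyl trans-3-{[2-(methylsulfanyl)phenyl]carbamoyl}cyclobutane-1-carboxylate | COC(=O)[C@H]1C[C@H](C(=O)Nc2ccccc2SC)C1 | intermediate
17 | methyl r-1,t-2,t-3,t-4-2,4-bis[4-(benzyloxy)-3-methoxyphenyl]-3-{[2-(methylsulfanyl)phenyl]carbamoyl}cyclobutane-1-carboxylate (amide cis to both aryls, ester trans) | COc1cc([C@@H]2[C@@H](C(=O)OC)[C@H](c3ccc(OCc4ccccc4)c(OC)c3)[C@@H]2C(=O)Nc2ccccc2SC)ccc1OCc1ccccc1 | intermediate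
18 | methyl r-1,t-2,t-3,t-4-2,4-bis[4-(benzyloxy)-3-methoxyphenyl]-3-{(tert-butoxycarbonyl)[2-(methylsulfanyl)phenyl]carbamoyl}cyclobutane-1-carboxylate (N-Boc anilide) | COc1cc([C@@H]2[C@@H](C(=O)OC)[C@H](c3ccc(OCc4ccccc4)c(OC)c3)[C@@H]2C(=O)N(C(=O)OC(C)(C)C)c2ccccc2SC)ccc1OCc1ccccc1 | intermediate
19 | r-1,c-2,t-3,c-4-2,4-bis[4-(benzyloxy)-3-methoxyphenyl]-3-(methoxycarbonyl)cyclobutane-1-carboxylic acid | COc1cc([C@@H]2[C@@H](C(=O)OC)[C@H](c3ccc(OCc4ccccc4)c(OC)c3)[C@@H]2C(=O)O)ccc1OCc1ccccc1 | intermediate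
20 | methyl r-1,t-2,t-3,t-4-2,4-bis[4-(benzyloxy)-3-methoxyphenyl]-3-(chlorocarbonyl)cyclobutane-1-carboxylate (acid chloride) | COc1cc([C@@H]2[C@@H](C(=O)OC)[C@H](c3ccc(OCc4ccccc4)c(OC)c3)[C@@H]2C(=O)Cl)ccc1OCc1ccccc1 | intermediate
21 | 1-methyl 3-[(4R,4aR,6R,7R,7aS)-2,4,7-trimethyloctahydro-1H-cyclopenta[c]pyridin-6-yl] r-1,t-2,t-3,t-4-2,4-bis[4-(benzyloxy)-3-methoxyphenyl]cyclobutane-1,3-dicarboxylate | COc1cc([C@@H]2[C@@H](C(=O)OC)[C@H](c3ccc(OCc4ccccc4)c(OC)c3)[C@@H]2C(=O)O[C@@H]2C[C@H]3[C@H](CN(C)C[C@@H]3C)[C@H]2C)ccc1OCc1ccccc1 | intermediate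
22 | r-1,t-2,t-3,t-4-2,4-bis[4-(benzyloxy)-3-methoxyphenyl]-3-({[(4R,4aR,6R,7R,7aS)-2,4,7-trimethyloctahydro-1H-cyclopenta[c]pyridin-6-yl]oxy}carbonyl)cyclobutane-1-carboxylic acid | COc1cc([C@@H]2[C@@H](C(=O)O)[C@H](c3ccc(OCc4ccccc4)c(OC)c3)[C@@H]2C(=O)O[C@@H]2C[C@H]3[C@H](CN(C)C[C@@H]3C)[C@H]2C)ccc1OCc1ccccc1 | intermediate
23 | 1-[(4R,4aR,6S,7R,7aS)-2,4,7-trimethyloctahydro-1H-cyclopenta[c]pyridin-6-yl] 3-[(4R,4aR,6R,7R,7aS)-2,4,7-trimethyloctahydro-1H-cyclopenta[c]pyridin-6-yl] r-1,t-2,t-3,t-4-2,4-bis[4-(benzyloxy)-3-methoxyphenyl]cyclobutane-1,3-dicarboxylate | COc1cc([C@@H]2[C@@H](C(=O)O[C@H]3C[C@H]4[C@H](CN(C)C[C@@H]4C)[C@H]3C)[C@H](c3ccc(OCc4ccccc4)c(OC)c3)[C@@H]2C(=O)O[C@@H]2C[C@H]3[C@H](CN(C)C[C@@H]3C)[C@H]2C)ccc1OCc1ccccc1 | intermediate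
24 | CNP0283097.4: 1-[(4R,4aR,6S,7R,7aS)-2,4,7-trimethyloctahydro-1H-cyclopenta[c]pyridin-6-yl] 3-[(4R,4aR,6R,7R,7aS)-2,4,7-trimethyloctahydro-1H-cyclopenta[c]pyridin-6-yl] r-1,t-2,t-3,t-4-2,4-bis(4-hydroxy-3-methoxyphenyl)cyclobutane-1,3-dicarboxylate | COc1cc([C@@H]2[C@@H](C(=O)O[C@H]3C[C@H]4[C@H](CN(C)C[C@@H]4C)[C@H]3C)[C@H](c3ccc(O)c(OC)c3)[C@@H]2C(=O)O[C@@H]2C[C@H]3[C@H](CN(C)C[C@@H]3C)[C@H]2C)ccc1O | target

**Step count and risks**

Total step count: 15. Longest linear sequence: 11 steps (steps 1–7, then 12–15).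

Steps most likely to fail:

Step 4 (key step). The vinyl group may insert with poor facial discrimination relative to the C4 methyl group, because insertion at cobalt is kinetic and irreversible. The six-membered tether may also cyclise so slowly that the N-oxide strips the metal first. The fallback sets out from 5 and comes back to the route at 11; it replaces the cobalt cycloaddition by a reversible early-metal reductive bicyclisation followed by a separate carbonylation. The carbamate of 5 is reduced first (LiAlH4, THF, 0 → 40 °C) to the tertiary amine (R)-N-(but-2-yn-1-yl)-N,2-dimethylbut-3-en-1-amine F1. Zirconocene-mediated bicyclisation (Cp2ZrCl2, 2 n-BuLi, THF, −78 °C → rt) should give the zirconabicycle (4R,4aR)-6,6-di(cyclopentadienyl)-2,4,7-trimethyl-1,2,3,4,4a,5-hexahydro-6-zirconacyclopenta[c]pyridine F2; because metallacycle formation is reversible, the diastereomer with the equatorial C4 methyl should accumulate. Carbon monoxide (1 atm, 0 °C) and dilute HCl should then give the N-methyl enone (4R,4aR)-2,4,7-trimethyl-1,2,3,4,4a,5-hexahydro-6H-cyclopenta[c]pyridin-6-one F3. Hydrogenation and methoxide equilibration as in step 5 should lead through the 7-epimer (4R,4aR,7S,7aS)-2,4,7-trimethyloctahydro-6H-cyclopenta[c]pyridin-6-one F4 to the ketone (4R,4aR,7R,7aS)-2,4,7-trimethyloctahydro-6H-cyclopenta[c]pyridin-6-one F5, and NaBH4 (MeOH, −20 °C) should give 11.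

Step 12. Acyl substitution at the carbonyl group shielded by two cis aryl groups may be too slow with a secondary alcohol, so that base-induced enolisation and epimerisation of the ring carbon to the more stable trans arrangement takes over. The fallback sets out from 11 and 19 and comes back at 21; it makes the C–O bond at C6 instead of at the acyl carbon. Alcohol 11 is inverted by a Mitsunobu reaction with 4-nitrobenzoic acid (PPh3, DIAD, THF) to (4R,4aR,6S,7R,7aS)-2,4,7-trimethyloctahydro-1H-cyclopenta[c]pyridin-6-yl 4-nitrobenzoate F6. Methanolysis (K2CO3, MeOH) gives the C6-epimeric alcohol (4R,4aR,6S,7R,7aS)-2,4,7-trimethyloctahydro-1H-cyclopenta[c]pyridin-6-ol F7. A Mitsunobu esterification of acid 19 with F7 (PPh3, DIAD, THF) should then give 21 with inversion (6S to 6R), the acid never being activated.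

Step 14. The oxyphosphonium intermediate may eliminate to the cyclopentene, or the carboxylate may attack phosphorus (acyloxyphosphonium path) and give ester with retention. The fallback sets out from 22 and 11 and comes back at 23; it swaps the roles so that inversion is done with a small acid and the large acid is attached with retention. Alcohol 11 is first inverted through the nitrobenzoate F6 to the epimeric alcohol F7 as described for step 12. Acid 22 is converted with 1-chloro-N,N,2-trimethylprop-1-en-1-amine into the acid chloride (4R,4aR,6R,7R,7aS)-2,4,7-trimethyloctahydro-1H-cyclopenta[c]pyridin-6-yl r-1,c-2,t-3,c-4-2,4-bis[4-(benzyloxy)-3-methoxyphenyl]-3-(chlorocarbonyl)cyclobutane-1-carboxylate F8, which acylates F7 (DMAP, CH2Cl2) to give 23.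

**Further compounds**

F1 | step 4 | (R)-N-(but-2-yn-1-yl)-N,2-dimethylbut-3-en-1-amine | CC#CCN(C)C[C@@H](C=C)C
F2 | step 4 | (4R,4aR)-6,6-di(cyclopentadienyl)-2,4,7-trimethyl-1,2,3,4,4a,5-hexahydro-6-zirconacyclopenta[c]pyridine | [Zr]1(C3C=CC=C3)(C3C=CC=C3)C[C@H]2C(CN(C)C[C@@H]2C)=C1C
F3 | step 4 | (4R,4aR)-2,4,7-trimethyl-1,2,3,4,4a,5-hexahydro-6H-cyclopenta[c]pyridin-6-one | O=C1C[C@H]2C(CN(C)C[C@@H]2C)=C1C
F4 | step 4 | (4R,4aR,7S,7aS)-2,4,7-trimethyloctahydro-6H-cyclopenta[c]pyridin-6-one | O=C1C[C@H]2[C@H](CN(C)C[C@@H]2C)[C@@H]1C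
F5 | step 4 | (4R,4aR,7R,7aS)-2,4,7-trimethyloctahydro-6H-cyclopenta[c]pyridin-6-one | O=C1C[C@H]2[C@H](CN(C)C[C@@H]2C)[C@H]1C
F6 | step 12 | (4R,4aR,6S,7R,7aS)-2,4,7-trimethyloctahydro-1H-cyclopenta[c]pyridin-6-yl 4-nitrobenzoate | O=C(O[C@H]1C[C@H]2[C@H](CN(C)C[C@@H]2C)[C@H]1C)c1ccc(cc1)[N+](=O)[O-]
F7 | step 12 | (4R,4aR,6S,7R,7aS)-2,4,7-trimethyloctahydro-1H-cyclopenta[c]pyridin-6-ol | O[C@H]1C[C@H]2[C@H](CN(C)C[C@@H]2C)[C@H]1C
F8 | step 14 | (4R,4aR,6R,7R,7aS)-2,4,7-trimethyloctahydro-1H-cyclopenta[c]pyridin-6-yl r-1,c-2,t-3,c-4-2,4-bis[4-(benzyloxy)-3-methoxyphenyl]-3-(chlorocarbonyl)cyclobutane-1-carboxylate | COc1cc([C@@H]2[C@@H](C(=O)Cl)[C@H](c3ccc(OCc4ccccc4)c(OC)c3)[C@@H]2C(=O)O[C@@H]2C[C@H]3[C@H](CN(C)C[C@@H]3C)[C@H]2C)ccc1OCc1ccccc1
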